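**Retrosynthetic overview**
- The target is 5,6,7,2',3',4',5'-heptamethoxyflavone. Rings A and B are bought as benzenes, and only ring C (the pyranone) is built, in the last step, by oxidative cyclisation of a 2'-hydroxychalcone.
- Key C–C disconnection (flavone C2–C3, the chalcone Cα–Cβ bond): intermolecular Claisen–Schmidt aldol condensation of 6-hydroxy-2,3,4-trimethoxyacetophenone (ring A) with 2,3,4,5-tetramethoxybenzaldehyde (ring B).
- Ring A ketone: ortho C-acetylation of 3,4,5-trimethoxyphenol.
- Ring B aldehyde: 2,3,4-trimethoxybenzaldehyde, then Dakin oxidation, O-methylation and formylation of the symmetric 1,2,3,4-tetramethoxybenzene.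

Assumption: the target has no stereocentre and is achiral, so no asymmetric step is needed; the only stereochemical feature on the way is the E double bond of the chalcone intermediate.

**Route**

Step 1
Reactants: 1 2,3,4-trimethoxybenzaldehyde
Product: 3 2,3,4-trimethoxyphenol, via 2,3,4-trimethoxyphenyl formate 2 (not isolated)
Conditions: 30% aq H2O2 (1.3 equiv), conc. H2SO4 (cat.), MeOH, rt, 16 h
Reagents that add atoms: hydrogen peroxide, OO
Why: Dakin-type Baeyer–Villiger oxidation in which the electron-rich aryl group (ortho- and para-OMe) migrates to oxygen and the resulting aryl formate is methanolysed in the same acidic flask.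

Step 2
Reactants: 3 2,3,4-trimethoxyphenol
Product: 4 1,2,3,4-tetramethoxybenzene
Conditions: MeI (1.5 equiv), K2CO3 (2 equiv), acetone, reflux, 12 h
Reagents that add atoms: iodomethane, CI
Why: Williamson ether synthesis, an SN2 O-methylation of the potassium phenolate that has no competing nucleophilic site.

Step 3
Reactants: 4 1,2,3,4-tetramethoxybenzene
Product: 6 2,3,4,5-tetramethoxybenzaldehyde, via 1-[chloro(methoxy)methyl]-2,3,4,5-tetramethoxybenzene 5 (not isolated)
Conditions: Cl2CHOMe (1.2 equiv), TiCl4 (2 equiv), CH2Cl2, 0 °C, 1 h; then ice/1 M HCl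
Reagents that add atoms: dichloromethyl methyl ether, COC(Cl)Cl; water, O
Why: Rieche formylation (Friedel–Crafts type) of an arene whose two free positions are equivalent by symmetry and activated ortho/para by methoxy groups, so one regioisomer forms and the formyl group then deactivates the ring against a second substitution.

Step 4
Reactants: 7 3,4,5-trimethoxyphenol
Product: 9 1-(6-hydroxy-2,3,4-trimethoxyphenyl)ethan-1-one, via O,O-difluoroboron chelate of 1-(6-hydroxy-2,3,4-trimethoxyphenyl)ethan-1-one 8 (not isolated)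
Conditions: AcOH (5 equiv), BF3·OEt2 (excess), 90 °C, 2 h; then H2O, 60 °C
Reagents that add atoms: acetic acid, CC(=O)O
Why: BF3-promoted Friedel–Crafts (Fries-type) C-acetylation ortho to the phenol, where both ortho positions are equivalent and the stable six-membered difluoroboron chelate drives the reaction and blocks a second acylation before it is hydrolysed at work-up.

Step 5
Reactants: 9 1-(6-hydroxy-2,3,4-trimethoxyphenyl)ethan-1-one; 6 2,3,4,5-tetramethoxybenzaldehyde (1.1 equiv)
Product: 11 (E)-1-(6-hydroxy-2,3,4-trimethoxyphenyl)-3-(2,3,4,5-tetramethoxyphenyl)prop-2-en-1-one, via 3-hydroxy-1-(6-hydroxy-2,3,4-trimethoxyphenyl)-3-(2,3,4,5-tetramethoxyphenyl)propan-1-one 10 (not isolated)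
Conditions: KOH (50% aq, 10 equiv), EtOH, rt, 36 h; then 2 M HCl, 0 °C
Reagents that add atoms: none
Why: Claisen–Schmidt crossed aldol condensation in which only the methyl ketone can enolise and only the aldehyde is a good acceptor, and E1cB dehydration of the aldol adduct gives the thermodynamically favoured conjugated E-enone.

Step 6
Reactants: 11 (E)-1-(6-hydroxy-2,3,4-trimethoxyphenyl)-3-(2,3,4,5-tetramethoxyphenyl)prop-2-en-1-one
Product: 14 agehoustin B (5,6,7-trimethoxy-2-(2,3,4,5-tetramethoxyphenyl)-4H-chromen-4-one), via 5,6,7-trimethoxy-2-(2,3,4,5-tetramethoxyphenyl)chroman-4-one 12 (not isolated), via 3-iodo-5,6,7-trimethoxy-2-(2,3,4,5-tetramethoxyphenyl)chroman-4-one 13 (not isolated)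
Conditions: I2 (10 mol %), DMSO, 130 °C, 2 h; then aq Na2S2O3
Reagents that add atoms: none
Why: Iodine/DMSO oxidative cyclisation of a 2'-hydroxychalcone, in which intramolecular oxa-Michael addition closes ring C and α-iodination followed by dehydroiodination introduces the C2=C3 double bond while DMSO reoxidises HI to I2, and in which the racemic stereocentres of the intermediates disappear in the achiral flavone.

**Compound list**

1 | 2,3,4-trimethoxybenzaldehyde | COc1ccc(C=O)c(OC)c1OC | starting material
2 | 2,3,4-trimethoxyphenyl formate | COc1ccc(OC=O)c(OC)c1OC | intermediate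
3 | 2,3,4-trimethoxyphenol | COc1ccc(O)c(OC)c1OC | intermediate
4 | 1,2,3,4-tetramethoxybenzene | COc1ccc(OC)c(OC)c1OC | intermediate
5 | 1-[chloro(methoxy)methyl]-2,3,4,5-tetramethoxybenzene (racemic) | COC(Cl)c1cc(OC)c(OC)c(OC)c1OC | intermediate
6 | 2,3,4,5-tetramethoxybenzaldehyde | COc1cc(C=O)c(OC)c(OC)c1OC | intermediate
7 | 3,4,5-trimethoxyphenol | COc1cc(O)cc(OC)c1OC | starting material
8 | O,O-difluoroboron chelate of 1-(6-hydroxy-2,3,4-trimethoxyphenyl)ethan-1-one (phenolate O and ketone O on boron, six-membered ring) | CC1=[O+][B-](F)(F)Oc2cc(OC)c(OC)c(OC)c12 | intermediate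
9 | 1-(6-hydroxy-2,3,4-trimethoxyphenyl)ethan-1-one | CC(=O)c1c(O)cc(OC)c(OC)c1OC | intermediate
10 | 3-hydroxy-1-(6-hydroxy-2,3,4-trimethoxyphenyl)-3-(2,3,4,5-tetramethoxyphenyl)propan-1-one (racemic aldol adduct) | COc1cc(C(O)CC(=O)c2c(O)cc(OC)c(OC)c2OC)c(OC)c(OC)c1OC | intermediate
11 | (E)-1-(6-hydroxy-2,3,4-trimethoxyphenyl)-3-(2,3,4,5-tetramethoxyphenyl)prop-2-en-1-one | COc1cc(/C=C/C(=O)c2c(O)cc(OC)c(OC)c2OC)c(OC)c(OC)c1OC | intermediate
12 | 5,6,7-trimethoxy-2-(2,3,4,5-tetramethoxyphenyl)chroman-4-one (racemic flavanone) | COc1cc(C2CC(=O)c3c(OC)c(OC)c(OC)cc3O2)c(OC)c(OC)c1OC | intermediate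
13 | 3-iodo-5,6,7-trimethoxy-2-(2,3,4,5-tetramethoxyphenyl)chroman-4-one (racemic) | COc1cc(C2Oc3cc(OC)c(OC)c(OC)c3C(=O)C2I)c(OC)c(OC)c1OC | intermediate
14 | agehoustin B, 5,6,7-trimethoxy-2-(2,3,4,5-tetramethoxyphenyl)-4H-chromen-4-one (achiral) | COc1cc(-c2cc(=O)c3c(OC)c(OC)c(OC)cc3o2)c(OC)c(OC)c1OC | target

**Step count and risks**

Total step count: 6. Longest linear sequence: 5 steps (steps 1, 2, 3, 5, 6); step 4 is the one-step ring A branch.

The three steps most likely to fail:

Step 3 (Rieche formylation). The risk is TiCl4-mediated cleavage of the methoxy group ortho to the new formyl group, or incomplete conversion. The fallback sets out from 4 and comes back at 6. Directed ortho-lithiation of 4 (n-BuLi, TMEDA, THF, 0 °C) gives (2,3,4,5-tetramethoxyphenyl)lithium F1. Addition of DMF at −78 °C gives lithium (dimethylamino)(2,3,4,5-tetramethoxyphenyl)methanolate F2, which collapses to aldehyde 6 on quenching with dilute HCl. No Lewis acid is present, so demethylation cannot occur, and the symmetry of 4 again allows only one regioisomer.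

Step 5 (Claisen–Schmidt condensation). The risk is slow conversion, because the ketone is present as its phenolate and flanked by two ortho substituents, and the aldehyde is electron-rich; Cannizzaro loss of 6 can compete. Partial closure of 11 to 12 is harmless because both go on to 14. The fallback sets out from 6 and 9 and comes back at 14. Pinnick oxidation of 6 (NaClO2, NaH2PO4, 2-methyl-2-butene, t-BuOH/H2O, rt) gives 2,3,4,5-tetramethoxybenzoic acid F3. (COCl)2 with cat. DMF in CH2Cl2 converts it to 2,3,4,5-tetramethoxybenzoyl chloride F4. Ketone 9 is deprotonated with LiN(SiMe3)2 (4 equiv, THF, −78 °C) and C-acylated by F4 in an intermolecular Claisen condensation. This gives 1-(6-hydroxy-2,3,4-trimethoxyphenyl)-3-(2,3,4,5-tetramethoxyphenyl)propane-1,3-dione F5. Cyclodehydration of F5 (cat. H2SO4, AcOH, 100 °C) closes ring C and gives 14 directly.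

Step 6 (I2/DMSO oxidative cyclisation). The risk is HI-mediated cleavage of the 5-methoxy group peri to the carbonyl, or iodination at C8 of ring A, at 130 °C. The fallback sets out from 11 and comes back at 14. NaOAc in refluxing EtOH isomerises 11 to flavanone 12, which is now isolated. DDQ (2 equiv) in refluxing 1,4-dioxane dehydrogenates 12 to 14 without any iodine or HI. This detour makes no compound outside the compound list (F0).

**Further compounds**

F1 | step 3 | (2,3,4,5-tetramethoxyphenyl)lithium | [Li]c1cc(OC)c(OC)c(OC)c1OC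
F2 | step 3 | lithium (dimethylamino)(2,3,4,5-tetramethoxyphenyl)methanolate (racemic) | [Li+].[O-]C(N(C)C)c1cc(OC)c(OC)c(OC)c1OC
F3 | step 5 | 2,3,4,5-tetramethoxybenzoic acid | COc1cc(C(=O)O)c(OC)c(OC)c1OC
F4 | step 5 | 2,3,4,5-tetramethoxybenzoyl chloride | COc1cc(C(=O)Cl)c(OC)c(OC)c1OC
F5 | step 5 | 1-(6-hydroxy-2,3,4-trimethoxyphenyl)-3-(2,3,4,5-tetramethoxyphenyl)propane-1,3-dione | COc1cc(C(=O)CC(=O)c2c(O)cc(OC)c(OC)c2OC)c(OC)c(OC)c1OC
F0 | step 6 | none | none
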